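**Retrosynthetic overview**

1. The route rests on one feature: the trans C4–C5 epoxide with methyl C15 on C4, lying next to the lactone carbinol C6 that is shared by the ten-membered carbocycle (C1–C10) and the butenolide ring (O6–C6–C7=C11–C12). This is the oxide of an E-trisubstituted allylic alcohol.
2. With the epoxide oxygen removed and the C10 and C13 acetates held as silyl ethers, C5–C6, C4–C15 and O6–C12 are cut together. This gives a terminal alkyne (C4≡C5), the C6 aldehyde, Me2Zn and the C12 methyl ester of an acyclic (Z)-formyl enoate; forward, the ten-membered ring closes first and the butenolide second, in one flask.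
3. The (Z)-formyl enoate C6/C7=C11/C12 is unmasked from a 3,4-disubstituted 2-silylfuran by singlet oxygen, the silicon-bearing carbon becoming C12.
4. C1–C2 comes from a butynyl Grignard addition to a γ-lactone, C8 from asymmetric transfer hydrogenation of a furyl ketone, and C9–C10 with the C10 stereocentre from a copper bis(oxazoline) Mukaiyama aldol of the furyl enol silane with methyl pyruvate.
5. The furan, with C13 and the ring silicon in place, comes from diethyl furan-3,4-dicarboxylate by reduction and a 1,4 O→C silyl shift. Ring order: furan (masked C6/C12), γ-lactone (temporary), ten-membered carbocycle, butenolide, epoxide.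

Key step: step 16

Numbering: C1 ketone carbon, C2, C3, C4 (epoxide carbon bearing methyl C15), C5 (epoxide CH), C6 (lactone O–CH), C7 and C11 (butenolide alkene), C12 (lactone carbonyl), C13 (acetoxymethyl carbon), C8 (propanoate carbon), C9, C10 (acetate carbon bearing methyl C14). O6, O8, O10 are the oxygens on those carbons.

Abbreviations: TES = triethylsilyl, TBS = tert-butyldimethylsilyl, TMS = trimethylsilyl, Fur = 4-[(tert-butyldimethylsilyloxy)methyl]-5-(triethylsilyl)furan-3-yl.

Assumption: compound 16, the (R,R)-t-Bu-box ligand, IMes and RuCl(p-cymene)[(S,S)-TsDPEN] are purchased. The sense of induction in steps 8 and 9 is taken to follow that of simple aryl ketone substrates. Hydroxy ketones 18 and 19 are drawn open-chain although they equilibrate with their five-membered lactols.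

**Route**

Step 1
Reactants: 1 diethyl furan-3,4-dicarboxylate
Product: 2 furan-3,4-diyldimethanol
Conditions: LiAlH4, THF, 0 °C to rt; aq. NaOH work-up
Reagents that add atoms: none
Why: Hydride reduction of both esters to the primary alcohols is routine and the furan ring is inert to LiAlH4 (ester reduction).

Step 2
Reactants: 2 furan-3,4-diyldimethanol
Product: 3 3,4-bis[(triethylsilyloxy)methyl]furan
Conditions: TESCl, imidazole, CH2Cl2, 0 °C to rt
Reagents that add atoms: chlorotriethylsilane, CC[Si](Cl)(CC)CC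
Why: Silylation of two primary alcohols with a silyl chloride and imidazole should give the symmetric bis-silyl ether.

Step 3
Reactants: 3 3,4-bis[(triethylsilyloxy)methyl]furan
Product: 5 3-[(tert-butyldimethylsilyloxy)methyl]-2-(triethylsilyl)-4-[(triethylsilyloxy)methyl]furan, via alkoxide 4 (not isolated)
Conditions: n-BuLi (1.1 equiv), HMPA, THF, −78 to 0 °C; then TBSCl, 0 °C to rt
Reagents that add atoms: tert-butylchlorodimethylsilane, CC(C)(C)[Si](C)(C)Cl
Why: Deprotonation of a furan α-position triggers a 1,4 O→C silyl shift (retro-Brook rearrangement) from the neighbouring silyloxymethyl arm, so silicon lands on the future C12 and the freed alkoxide 4 on the future C13 is capped in the same flask with TBSCl, one equivalent of base limiting the shift to one side of the symmetric furan.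

Step 4
Reactants: 5 3-[(tert-butyldimethylsilyloxy)methyl]-2-(triethylsilyl)-4-[(triethylsilyloxy)methyl]furan
Product: 6 4-[(tert-butyldimethylsilyloxy)methyl]-5-(triethylsilyl)furan-3-carbaldehyde
Conditions: (COCl)2, DMSO, CH2Cl2, −78 to −30 °C; then Et3N, −78 °C to rt
Reagents that add atoms: none
Why: Under Swern conditions a primary triethylsilyl ether is cleaved and oxidised directly to the aldehyde, while the more robust TBS ether and the ring C–Si bond should stay intact (Swern oxidation with in situ desilylation).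

Step 5
Reactants: 6 4-[(tert-butyldimethylsilyloxy)methyl]-5-(triethylsilyl)furan-3-carbaldehyde
Product: 7 rac-1-Fur-ethanol
Conditions: MeMgBr, THF, −78 to 0 °C; aq. NH4Cl
Reagents that add atoms: methylmagnesium bromide, C[Mg]Br
Why: Grignard addition to the aldehyde introduces C9 and gives a racemic carbinol whose stereocentre is erased in the next step.

Step 6
Reactants: 7 rac-1-Fur-ethanol
Product: 8 1-Fur-ethanone
Conditions: Dess–Martin periodinane, NaHCO3, CH2Cl2, rt
Reagents that add atoms: none
Why: Buffered Dess–Martin oxidation of the secondary furyl carbinol to the methyl ketone is mild enough for both silyl groups.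

Step 7
Reactants: 8 1-Fur-ethanone
Product: 9 1-Fur-1-(trimethylsilyloxy)ethene
Conditions: TMSOTf, Et3N, CH2Cl2, 0 °C
Reagents that add atoms: trimethylsilyl trifluoromethanesulfonate, C[Si](C)(C)OS(=O)(=O)C(F)(F)F
Why: Soft enolisation of the methyl ketone, which can enolise only towards C9, gives the enol silane needed for the Mukaiyama aldol.

Step 8
Reactants: 9 1-Fur-1-(trimethylsilyloxy)ethene; 10 methyl pyruvate
Product: 12 methyl (2R)-2-hydroxy-2-methyl-4-oxo-4-Fur-butanoate, via trimethylsilyl ether 11 (not isolated)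
Conditions: Cu(OTf)2 (10 mol %), (R,R)-t-Bu-box (11 mol %), THF, −78 °C; then aq. citric acid, THF/MeOH, 0 °C
Reagents that add atoms: none
Why: In this catalytic enantioselective Mukaiyama aldol the pyruvate chelates the divalent copper bis(oxazoline) complex through both carbonyls and the enol silane attacks the open ketone face, so the (R,R) ligand should set C10 as (R) (the mirror image of the sense known for the (S,S) complex with aryl ketone enol silanes), and mild acid then cleaves the trimethylsilyl ether 11.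

Step 9
Reactants: 12 methyl (2R)-2-hydroxy-2-methyl-4-oxo-4-Fur-butanoate
Product: 14 (3R,5S)-3-hydroxy-3-methyl-5-Fur-oxolan-2-one, via hydroxy ester 13 (not isolated)
Conditions: RuCl(p-cymene)[(S,S)-TsDPEN] (2 mol %), HCO2H/Et3N (5:2), CH2Cl2, rt; then PPTS (cat.), toluene, 50 °C
Reagents that add atoms: none
Why: Noyori-type asymmetric transfer hydrogenation reduces the heteroaryl ketone under catalyst control, the (S,S) catalyst being expected to give the (S) carbinol at C8 as with simple aryl alkyl ketones, and the γ-hydroxy ester 13 then lactonises under mild acid, helped by the fully substituted C10.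

Step 10
Reactants: 14 (3R,5S)-3-hydroxy-3-methyl-5-Fur-oxolan-2-one
Product: 15 (3R,5S)-3-methyl-5-Fur-3-(triethylsilyloxy)oxolan-2-one
Conditions: TESOTf, 2,6-lutidine, CH2Cl2, −78 to 0 °C
Reagents that add atoms: triethylsilyl trifluoromethanesulfonate, CC[Si](CC)(CC)OS(=O)(=O)C(F)(F)F
Why: A silyl triflate with 2,6-lutidine silylates the hindered tertiary α-hydroxy lactone, protecting O10 for the organometallic and nickel steps.

Step 11
Reactants: 15 (3R,5S)-3-methyl-5-Fur-3-(triethylsilyloxy)oxolan-2-one; 16 (4-bromobut-1-yn-1-yl)trimethylsilane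
Product: 18 (6R,8S)-8-hydroxy-6-methyl-8-Fur-6-(triethylsilyloxy)-1-(trimethylsilyl)oct-1-yn-5-one, via Grignard reagent 17 (not isolated)
Conditions: 16, Mg, THF, rt; then 15, THF, −78 to −40 °C; aq. NH4Cl
Reagents that add atoms: none
Why: Grignard addition to the γ-lactone should stop at the ketone stage because the tetrahedral magnesium hemiketal next to the quaternary C10 persists at low temperature and opens only on work-up, forming C1–C2 without touching C8 or C10 (lactone to γ-hydroxy ketone).

Step 12
Reactants: 18 (6R,8S)-8-hydroxy-6-methyl-8-Fur-6-(triethylsilyloxy)-1-(trimethylsilyl)oct-1-yn-5-one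
Product: 19 (6R,8S)-8-hydroxy-6-methyl-8-Fur-6-(triethylsilyloxy)oct-1-yn-5-one
Conditions: K2CO3, MeOH, 0 °C to rt
Reagents that add atoms: none
Why: Methanolysis of the alkynyl C–Si bond frees the terminal alkyne, while the tertiary TES ether, the primary TBS ether and the furyl C–Si bond are stable to K2CO3 in MeOH (protodesilylation).

Step 13
Reactants: 19 (6R,8S)-8-hydroxy-6-methyl-8-Fur-6-(triethylsilyloxy)oct-1-yn-5-one
Product: 20 (1S,3R)-3-methyl-4-oxo-1-Fur-3-(triethylsilyloxy)oct-7-yn-1-yl propanoate
Conditions: (EtCO)2O, Et3N, DMAP (cat.), CH2Cl2, 0 °C to rt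
Reagents that add atoms: propanoic anhydride, CCC(=O)OC(=O)CC
Why: DMAP-catalysed acylation of the secondary C8 alcohol, drained from its lactol equilibrium, should give the propanoate with retention at C8.

Step 14
Reactants: 20 (1S,3R)-3-methyl-4-oxo-1-Fur-3-(triethylsilyloxy)oct-7-yn-1-yl propanoate
Product: 23 (1S,3R)-1-[4-[(tert-butyldimethylsilyloxy)methyl]-2-hydroxy-5-oxo-2,5-dihydrofuran-3-yl]-3-methyl-4-oxo-3-(triethylsilyloxy)oct-7-yn-1-yl propanoate (lactol epimers), via endoperoxide 21 (not isolated), via silyl ester 22 (not isolated)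
Conditions: O2, visible light, tetraphenylporphyrin (cat.), CH2Cl2, −78 °C; then rt, wet silica gel
Reagents that add atoms: dioxygen, O=O
Why: Singlet oxygen adds across the furan in a [4+2] cycloaddition to endoperoxide 21, silicon then shifts from carbon to peroxide oxygen so that the silicon-bearing carbon becomes carboxyl C12 (silyl ester 22), and hydrolysis closes the γ-hydroxybutenolide with the lactol carbon at C6 (photo-oxygenation of a 2-silylfuran).

Step 15
Reactants: 23 the γ-hydroxybutenolide of step 14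
Product: 24 methyl (2Z,4S,6R)-2-[(tert-butyldimethylsilyloxy)methyl]-3-formyl-6-methyl-7-oxo-4-(propanoyloxy)-6-(triethylsilyloxy)undec-2-en-10-ynoate
Conditions: MeI, K2CO3, DMF, 0 °C
Reagents that add atoms: iodomethane, CI
Why: The hydroxybutenolide is a pseudo-acid whose anion is the ring-opened (Z)-formyl carboxylate, so alkylation with MeI should give the open methyl ester with the free aldehyde cis to it (carboxylate O-alkylation).

Step 16
Reactants: 24 the alkynyl (Z)-formyl enoate of step 15; 25 dimethylzinc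
Product: 27 ten-membered (4E,6R,8S,10R) butenolide with C4=C5 alkene bearing C15, C1 ketone, 12,6-lactone, C8 propanoate, C10 OTES and C13 OTBS, via alkoxide 26 (not isolated)
Conditions: Ni(cod)2 (25 mol %), IMes (25 mol %), Me2Zn (3 equiv), THF/toluene, rt, 24 added by syringe pump over 8 h to 0.003 M; aq. NH4Cl
Reagents that add atoms: dimethylzinc (25), C[Zn]C
Why: Proposed new method: zerovalent nickel carrying the small carbene IMes should bind the terminal alkyne and the C6 aldehyde of 24 and undergo oxidative cyclisation to a five-membered oxanickelacycle with C5–C6 formed at the unsubstituted alkyne carbon, after which methyl transfer from zinc to nickel and reductive elimination place C15 on C4 cis to C6, which is the E ring alkene of zinc alkoxide 26. The closest known reactions are the nickel-catalysed alkylative cyclisation of ynals with organozincs and the carbene-controlled endo-selective reductive macrocyclisation of terminal ynals with silanes, neither of which has been shown to transfer methyl while closing a ten-membered ring. The carbocycle closes in the 10-endo-dig mode (both alkyne carbons end up in the ring), and the butenolide then closes by 5-exo-trig acyl substitution of the C6 zinc alkoxide on the C12 methyl ester held cis across C7=C11, with loss of methoxide. The new C6 stereocentre is under substrate control only: the C8 stereocentre on the neighbouring sp2 carbon decides from which side the tether brings the alkyne to the aldehyde, and the configuration with O6 and O8 cis on the ring is the one needed but is not assured. The step needs endo over exo regiochemistry, which the terminal alkyne and a small carbene should secure, and alkyne–aldehyde coupling over conjugate pathways, ester ionisation and direct methyl addition, which the fully substituted C7=C11 alkene, the silyl ethers at C10 and C13 and slow addition at high dilution should secure.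

Step 17
Reactants: 27 the silyl-protected ten-membered butenolide of step 16
Product: 28 the corresponding (4E,6R,8S,10R) C10,C13-diol
Conditions: HF·pyridine, pyridine, THF, 0 °C to rt
Reagents that add atoms: none
Why: Buffered HF·pyridine removes the primary TBS ether and the tertiary TES ether without base, so the C8 propanoate should neither migrate to O10 nor hydrolyse (fluoride desilylation).

Step 18
Reactants: 28 the C10,C13-diol
Product: 29 the (4E,6R,8S,10R) C10,C13-diacetate
Conditions: Ac2O (excess), DMAP, Et3N, CH2Cl2, rt to 35 °C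
Reagents that add atoms: acetic anhydride, CC(=O)OC(C)=O
Why: DMAP-catalysed acetylation esterifies the primary C13 alcohol at once and the tertiary α-ketol C10 alcohol more slowly, the excess of anhydride keeping acetylation ahead of propanoate migration.

Step 19
Reactants: 29 the C10,C13-diacetate
Product: 30 CNP0285168.1, the (4R,5R,6S,8S,10R) epoxide
Conditions: mCPBA, NaHCO3, CH2Cl2, 0 °C
Reagents that add atoms: 3-chloroperoxybenzoic acid, OOC(=O)c1cccc(Cl)c1
Why: In this Prilezhaev epoxidation the electron-rich trisubstituted C4=C5 alkene reacts in preference to the electron-poor butenolide alkene, and in the conformer that avoids allylic 1,3-strain between C15 and C6 (H6 in the alkene plane) the ring blocks the inner face, so the peracid should add on the outer face syn to O6 and give the (4R,5R) epoxide.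

**Compound list**

1 | diethyl furan-3,4-dicarboxylate | CCOC(=O)c1cocc1C(=O)OCC | starting material
2 | furan-3,4-diyldimethanol | OCc1cocc1CO | intermediate
3 | 3,4-bis[(triethylsilyloxy)methyl]furan | CC[Si](CC)(CC)OCc1cocc1CO[Si](CC)(CC)CC | intermediate
4 | lithium [4-[(triethylsilyloxy)methyl]-2-(triethylsilyl)furan-3-yl]methanolate (not isolated) | CC[Si](CC)(CC)c1occ(CO[Si](CC)(CC)CC)c1CO[Li] | intermediate
5 | 3-[(tert-butyldimethylsilyloxy)methyl]-2-(triethylsilyl)-4-[(triethylsilyloxy)methyl]furan | CC[Si](CC)(CC)c1occ(CO[Si](CC)(CC)CC)c1CO[Si](C)(C)C(C)(C)C | intermediate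
6 | 4-[(tert-butyldimethylsilyloxy)methyl]-5-(triethylsilyl)furan-3-carbaldehyde | CC[Si](CC)(CC)c1occ(C=O)c1CO[Si](C)(C)C(C)(C)C | intermediate
7 | rac-1-Fur-ethanol | CC(O)c1coc([Si](CC)(CC)CC)c1CO[Si](C)(C)C(C)(C)C | intermediate
8 | 1-Fur-ethanone | CC(=O)c1coc([Si](CC)(CC)CC)c1CO[Si](C)(C)C(C)(C)C | intermediate
9 | 1-Fur-1-(trimethylsilyloxy)ethene | C=C(O[Si](C)(C)C)c1coc([Si](CC)(CC)CC)c1CO[Si](C)(C)C(C)(C)C | intermediate
10 | methyl pyruvate | CC(=O)C(=O)OC | starting material
11 | methyl (2R)-2-methyl-4-oxo-4-Fur-2-(trimethylsilyloxy)butanoate (not isolated) | COC(=O)[C@](C)(O[Si](C)(C)C)CC(=O)c1coc([Si](CC)(CC)CC)c1CO[Si](C)(C)C(C)(C)C | intermediate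
12 | methyl (2R)-2-hydroxy-2-methyl-4-oxo-4-Fur-butanoate | COC(=O)[C@](C)(O)CC(=O)c1coc([Si](CC)(CC)CC)c1CO[Si](C)(C)C(C)(C)C | intermediate
13 | methyl (2R,4S)-2,4-dihydroxy-2-methyl-4-Fur-butanoate (not isolated) | COC(=O)[C@](C)(O)C[C@H](O)c1coc([Si](CC)(CC)CC)c1CO[Si](C)(C)C(C)(C)C | intermediate
14 | (3R,5S)-3-hydroxy-3-methyl-5-Fur-oxolan-2-one | O=C1O[C@H](c2coc([Si](CC)(CC)CC)c2CO[Si](C)(C)C(C)(C)C)C[C@@]1(C)O | intermediate
15 | (3R,5S)-3-methyl-5-Fur-3-(triethylsilyloxy)oxolan-2-one | O=C1O[C@H](c2coc([Si](CC)(CC)CC)c2CO[Si](C)(C)C(C)(C)C)C[C@@]1(C)O[Si](CC)(CC)CC | intermediate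
16 | (4-bromobut-1-yn-1-yl)trimethylsilane | C[Si](C)(C)C#CCCBr | starting material
17 | [4-(trimethylsilyl)but-3-yn-1-yl]magnesium bromide (not isolated) | C[Si](C)(C)C#CCC[Mg]Br | intermediate
18 | (6R,8S)-8-hydroxy-6-methyl-8-Fur-6-(triethylsilyloxy)-1-(trimethylsilyl)oct-1-yn-5-one | C[Si](C)(C)C#CCCC(=O)[C@](C)(O[Si](CC)(CC)CC)C[C@H](O)c1coc([Si](CC)(CC)CC)c1CO[Si](C)(C)C(C)(C)C | intermediate
19 | (6R,8S)-8-hydroxy-6-methyl-8-Fur-6-(triethylsilyloxy)oct-1-yn-5-one | C#CCCC(=O)[C@](C)(O[Si](CC)(CC)CC)C[C@H](O)c1coc([Si](CC)(CC)CC)c1CO[Si](C)(C)C(C)(C)C | intermediate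
20 | (1S,3R)-3-methyl-4-oxo-1-Fur-3-(triethylsilyloxy)oct-7-yn-1-yl propanoate | C#CCCC(=O)[C@](C)(O[Si](CC)(CC)CC)C[C@H](OC(=O)CC)c1coc([Si](CC)(CC)CC)c1CO[Si](C)(C)C(C)(C)C | intermediate
21 | (1S,3R)-1-[6-[(tert-butyldimethylsilyloxy)methyl]-1-(triethylsilyl)-2,3,7-trioxabicyclo[2.2.1]hept-5-en-5-yl]-3-methyl-4-oxo-3-(triethylsilyloxy)oct-7-yn-1-yl propanoate (not isolated) | CC[Si](CC)(CC)C12OOC(O1)C([C@@H](OC(=O)CC)C[C@@](C)(O[Si](CC)(CC)CC)C(=O)CCC#C)=C2CO[Si](C)(C)C(C)(C)C | intermediate
22 | triethylsilyl (2Z,4S,6R)-2-[(tert-butyldimethylsilyloxy)methyl]-3-formyl-6-methyl-7-oxo-4-(propanoyloxy)-6-(triethylsilyloxy)undec-2-en-10-ynoate (not isolated) | CC[Si](CC)(CC)OC(=O)/C(CO[Si](C)(C)C(C)(C)C)=C(\C=O)[C@@H](OC(=O)CC)C[C@@](C)(O[Si](CC)(CC)CC)C(=O)CCC#C | intermediate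
23 | (1S,3R)-1-[4-[(tert-butyldimethylsilyloxy)methyl]-2-hydroxy-5-oxo-2,5-dihydrofuran-3-yl]-3-methyl-4-oxo-3-(triethylsilyloxy)oct-7-yn-1-yl propanoate (lactol epimers) | O=C1OC(O)C([C@@H](OC(=O)CC)C[C@@](C)(O[Si](CC)(CC)CC)C(=O)CCC#C)=C1CO[Si](C)(C)C(C)(C)C | intermediate
24 | methyl (2Z,4S,6R)-2-[(tert-butyldimethylsilyloxy)methyl]-3-formyl-6-methyl-7-oxo-4-(propanoyloxy)-6-(triethylsilyloxy)undec-2-en-10-ynoate | C#CCCC(=O)[C@](C)(O[Si](CC)(CC)CC)C[C@H](OC(=O)CC)/C(C=O)=C(\CO[Si](C)(C)C(C)(C)C)C(=O)OC | intermediate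
25 | dimethylzinc | C[Zn]C | starting material
26 | methylzinc alkoxide of the ten-membered (4E,6R,8S,10R) C6 allylic alcohol with the C12 methyl ester still open (not isolated) | C[Zn]O[C@@H]1/C=C(C)/CCC(=O)[C@](C)(O[Si](CC)(CC)CC)C[C@H](OC(=O)CC)/C1=C(\CO[Si](C)(C)C(C)(C)C)C(=O)OC | intermediate
27 | ten-membered (4E,6R,8S,10R) 4,5-alkene 12,6-butenolide with C1 ketone, C8 propanoate, C10 OTES and C13 OTBS | CCC(=O)O[C@H]1C[C@@](C)(O[Si](CC)(CC)CC)C(=O)CC/C(C)=C/[C@H]2OC(=O)C(CO[Si](C)(C)C(C)(C)C)=C12 | intermediate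
28 | (4E,6R,8S,10R) C10,C13-diol of 27 | CCC(=O)O[C@H]1C[C@@](C)(O)C(=O)CC/C(C)=C/[C@H]2OC(=O)C(CO)=C12 | intermediate
29 | (4E,6R,8S,10R) C10,C13-diacetate | CCC(=O)O[C@H]1C[C@@](C)(OC(C)=O)C(=O)CC/C(C)=C/[C@H]2OC(=O)C(COC(C)=O)=C12 | intermediate
30 | CNP0285168.1, (4R,5R,6S,8S,10R) 4,5-epoxide | CCC(=O)O[C@H]1C[C@@](C)(OC(C)=O)C(=O)CC[C@@]2(C)O[C@@H]2[C@H]2OC(=O)C(COC(C)=O)=C12 | target

**Step count**

Total steps: 19. Longest linear sequence: 19 (1 to 30); compounds 10, 16 and 25 are purchased.

**Three steps most likely to fail**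

Step 16 (ten-membered alkylative closure and lactonisation). Alkyne oligomerisation or direct methyl transfer to the aldehyde may outrun the strained ten-membered closure. Bond formation at the internal alkyne carbon would give a nine-membered ring with an exocyclic alkene. Zerovalent nickel may insert into the allylic C8–O bond, and facial selectivity at C6 may be poor. The fallback uses known chemistry, sets out from lactone 15 and returns at 27:
- MeLi (THF, −78 °C) opens 15 to the methyl ketone (3R,5S)-5-hydroxy-3-methyl-5-Fur-3-(triethylsilyloxy)pentan-2-one F1.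
- Acylation as in step 13 gives its propanoate F2.
- The kinetic enolate of the methyl ketone (LiN(SiMe3)2, THF, −78 °C; the ketone can enolise only at C2) is alkylated with (E)-3-bromo-1-iodo-2-methylprop-1-ene to the (E)-vinyl iodide F3, which already holds C15 and the C4=C5 geometry.
- Photo-oxygenation and methylation as in steps 14 and 15 give hydroxybutenolide F4 and (Z)-formyl enoate F5.
- An intramolecular Nozaki–Hiyama–Kishi reaction (CrCl2, NiCl2 cat., DMSO/THF, high dilution) forms C5–C6 with retention of alkene geometry to give ring alcohol F6, which should lactonise on work-up or with a trace of PPTS to 27.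
- A chiral oxazoline–sulfonamide ligand on chromium can be added if substrate control at C6 is inadequate.

Step 19 (epoxidation). Reaction through the other ring conformer would give poor facial selectivity, and Baeyer–Villiger oxidation of the C1 ketone may compete. The fallback sets out from 27 and returns at 30:
- A catalyst-controlled Shi epoxidation of 27 (D-fructose-derived ketone, KHSO5 as 2KHSO5·KHSO4·K2SO4, K2CO3 buffer, MeCN/dimethoxymethane/water, 0 °C) gives epoxide F7. The chiral dioxirane selects the conformer that leads to the (4R,5R) oxide, and the silyl ethers are still in place so no acetate meets the basic buffer.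
- Desilylation with Bu4NF buffered with AcOH (THF, 0 °C) gives epoxy diol F8.
- Acetylation as in step 18 gives 30.

Step 11 (Grignard addition to the lactone). Premature opening of the hemiketal would allow a second addition, or the hindered carbonyl next to the quaternary C10 may react too slowly. The fallback sets out from 15 and returns at 19:
- Aminolysis of 15 with MeNHOMe·HCl and AlMe3 (CH2Cl2, 0 °C to rt) gives hydroxy Weinreb amide F9.
- TMSCl and imidazole cap O8 to give silyl ether F10.
- Grignard reagent 17 adds once to the amide to give ketone F11.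
- K2CO3 in MeOH removes both trimethylsilyl groups to give 19.

**Further compounds**

F1 | step 16 | (3R,5S)-5-hydroxy-3-methyl-5-Fur-3-(triethylsilyloxy)pentan-2-one | CC(=O)[C@](C)(O[Si](CC)(CC)CC)C[C@H](O)c1coc([Si](CC)(CC)CC)c1CO[Si](C)(C)C(C)(C)C
F2 | step 16 | (1S,3R)-3-methyl-4-oxo-1-Fur-3-(triethylsilyloxy)pentyl propanoate | CC(=O)[C@](C)(O[Si](CC)(CC)CC)C[C@H](OC(=O)CC)c1coc([Si](CC)(CC)CC)c1CO[Si](C)(C)C(C)(C)C
F3 | step 16 | (1S,3R,7E)-8-iodo-3,7-dimethyl-4-oxo-1-Fur-3-(triethylsilyloxy)oct-7-en-1-yl propanoate | I/C=C(\C)CCC(=O)[C@](C)(O[Si](CC)(CC)CC)C[C@H](OC(=O)CC)c1coc([Si](CC)(CC)CC)c1CO[Si](C)(C)C(C)(C)C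
F4 | step 16 | (1S,3R,7E)-1-[4-[(tert-butyldimethylsilyloxy)methyl]-2-hydroxy-5-oxo-2,5-dihydrofuran-3-yl]-8-iodo-3,7-dimethyl-4-oxo-3-(triethylsilyloxy)oct-7-en-1-yl propanoate | O=C1OC(O)C([C@@H](OC(=O)CC)C[C@@](C)(O[Si](CC)(CC)CC)C(=O)CC/C(C)=C/I)=C1CO[Si](C)(C)C(C)(C)C
F5 | step 16 | methyl (2Z,4S,6R,10E)-2-[(tert-butyldimethylsilyloxy)methyl]-3-formyl-11-iodo-6,10-dimethyl-7-oxo-4-(propanoyloxy)-6-(triethylsilyloxy)undeca-2,10-dienoate | I/C=C(\C)CCC(=O)[C@](C)(O[Si](CC)(CC)CC)C[C@H](OC(=O)CC)/C(C=O)=C(\CO[Si](C)(C)C(C)(C)C)C(=O)OC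
F6 | step 16 | ten-membered (4E,6R,8S,10R) C6 allylic alcohol with the C12 methyl ester still open | O[C@@H]1/C=C(C)/CCC(=O)[C@](C)(O[Si](CC)(CC)CC)C[C@H](OC(=O)CC)/C1=C(\CO[Si](C)(C)C(C)(C)C)C(=O)OC
F7 | step 19 | (4R,5R,6S,8S,10R) 4,5-epoxide of 27 with C10 OTES and C13 OTBS | CCC(=O)O[C@H]1C[C@@](C)(O[Si](CC)(CC)CC)C(=O)CC[C@@]2(C)O[C@@H]2[C@H]2OC(=O)C(CO[Si](C)(C)C(C)(C)C)=C12
F8 | step 19 | (4R,5R,6S,8S,10R) epoxy C10,C13-diol | CCC(=O)O[C@H]1C[C@@](C)(O)C(=O)CC[C@@]2(C)O[C@@H]2[C@H]2OC(=O)C(CO)=C12
F9 | step 11 | (2R,4S)-4-hydroxy-N-methoxy-N,2-dimethyl-4-Fur-2-(triethylsilyloxy)butanamide | CON(C)C(=O)[C@](C)(O[Si](CC)(CC)CC)C[C@H](O)c1coc([Si](CC)(CC)CC)c1CO[Si](C)(C)C(C)(C)C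
F10 | step 11 | (2R,4S)-N-methoxy-N,2-dimethyl-4-Fur-2-(triethylsilyloxy)-4-(trimethylsilyloxy)butanamide | CON(C)C(=O)[C@](C)(O[Si](CC)(CC)CC)C[C@H](O[Si](C)(C)C)c1coc([Si](CC)(CC)CC)c1CO[Si](C)(C)C(C)(C)C
F11 | step 11 | (6R,8S)-6-methyl-8-Fur-6-(triethylsilyloxy)-1-(trimethylsilyl)-8-(trimethylsilyloxy)oct-1-yn-5-one | C[Si](C)(C)C#CCCC(=O)[C@](C)(O[Si](CC)(CC)CC)C[C@H](O[Si](C)(C)C)c1coc([Si](CC)(CC)CC)c1CO[Si](C)(C)C(C)(C)C
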